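**Assumptions (one line):** an ene-reductase from a commercial panel gives the (R)-aldehyde in step 22. (R)-BINAP–Ru gives the (R)-β-hydroxy ester, as it does for methyl acetoacetate. The Frater–Seebach ethylation is 2,3-anti. 2-Bromobutanal is available.

**Retrosynthesis**
1. The target acid comes from oxidation of a primary alcohol. The C(d)=C(c) E-alkene comes from Julia–Kocienski olefination of an α-chiral aldehyde. That aldehyde comes from ene-reductase reduction of a 2-ethyl-dienal, which is built by two stabilised-ylide Wittig homologations of the dioxane aldehyde (this fixes the E-trisubstituted alkene).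
2. The dioxane aldehyde comes from periodate cleavage of a diol. The only ring closure is 6-exo opening of a tertiary epoxide by a secondary hydroperoxide, with inversion at C6. The hydroperoxide comes from SN2 displacement (inversion at C3) of a mesylate by H2O2.
3. The epoxide comes from Sharpless epoxidation of a (Z)-allylic alcohol. That alcohol comes from Negishi coupling of an alkyl iodide with a (Z)-vinyl iodide.
4. The alkyl iodide (C3/C4 stereodyad) comes from Frater–Seebach anti-alkylation of a Ru-BINAP-derived (R)-β-hydroxy ester, which comes from ethyl 3-hydroxypropanoate.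

---

**Step 1**
Reactants: 1 ethyl 3-hydroxypropanoate
Product: 2 ethyl 3-(TBDPS-oxy)propanoate
Conditions: TBDPSCl, imidazole, DMF, rt
Reagents that add atoms: TBDPSCl, CC(C)(C)[Si](Cl)(c1ccccc1)c1ccccc1
Why: Silylation protects the primary alcohol; no stereocentre is involved.

**Step 2**
Reactants: 2
Product: 3 3-(TBDPS-oxy)propanoic acid
Conditions: LiOH·H2O, THF/H2O, 0 °C to rt
Reagents that add atoms: water/hydroxide, O
Why: Saponification frees the acid needed for the acylation in step 3; TBDPS survives.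

**Step 3**
Reactants: 3
Product: 4 ethyl 5-(TBDPS-oxy)-3-oxopentanoate
Conditions: CDI, THF, rt; then Mg(O2CCH2CO2Et)2 (from potassium ethyl malonate, MgCl2, Et3N), rt
Reagents that add atoms: potassium ethyl malonate, CCOC(=O)CC(=O)[O-].[K+]
Why: Masamune–Brooks decarboxylative Claisen acylation gives the β-keto ester through the acyl-imidazolide.

**Step 4**
Reactants: 4
Product: 5 ethyl (3R)-3-hydroxy-5-(TBDPS-oxy)pentanoate
Conditions: [RuCl((R)-BINAP)(p-cymene)]Cl (1 mol %), H2 (5 atm), EtOH, 80 °C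
Reagents that add atoms: none
Why: Noyori asymmetric hydrogenation of the β-keto ester creates the C3 carbinol, the first stereocentre, by catalyst control.

**Step 5**
Reactants: 5
Product: 6 ethyl (2R,3R)-2-ethyl-3-hydroxy-5-(TBDPS-oxy)pentanoate
Conditions: LDA (2.3 equiv), THF, −78 to 0 °C; then EtI, DMPU, −40 to 0 °C
Reagents that add atoms: ethyl iodide, CCI
Why: In Frater–Seebach alkylation the Li-chelated dianion is attacked by EtI anti to the C3 side chain, giving the 2,3-anti product that sets C4.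

**Step 6**
Reactants: 6
Product: 7 ethyl (2R,3R)-2-ethyl-5-(TBDPS-oxy)-3-(TES-oxy)pentanoate
Conditions: TESCl, imidazole, DMF, rt
Reagents that add atoms: TESCl, CC[Si](Cl)(CC)CC
Why: A TES ether is orthogonal to TBDPS and leaves both stereocentres untouched.

**Step 7**
Reactants: 7
Product: 8 (2S,3R)-2-ethyl-5-(TBDPS-oxy)-3-(TES-oxy)pentan-1-ol
Conditions: LiAlH4, THF, 0 °C
Reagents that add atoms: none
Why: Ester reduction; the silyl ethers survive and the non-acidic C4 stays configured.

**Step 8**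
Reactants: 8
Product: 9 (2R,3R)-2-ethyl-1-iodo-5-(TBDPS-oxy)-3-(TES-oxy)pentane
Conditions: I2, PPh3, imidazole, CH2Cl2, 0 °C
Reagents that add atoms: iodine, II
Why: Appel-type iodination of the primary alcohol (SN2 at CH2) leaves C4 untouched.

**Step 9**
Reactants: 10 pent-2-yn-1-ol
Product: 11 (Z)-3-iodopent-2-en-1-ol
Conditions: Red-Al, Et2O, 0 °C; then EtOAc; I2, −78 °C
Reagents that add atoms: iodine, II
Why: Alkoxide-directed trans-hydroalumination followed by iodinolysis puts I at C3 cis to CH2OH, so Et is trans to CH2OH.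

**Step 10**
Reactants: 11
Product: 12 (Z)-TBS ether of 11
Conditions: TBSCl, imidazole, DMF, rt
Reagents that add atoms: TBSCl, C[Si](C)(Cl)C(C)(C)C
Why: Protects the allylic alcohol for the Pd coupling.

**Step 11**
Reactants: 9, 12
Product: 13 (Z)-TBS allyl ether: TBSOCH2CH=C(Et)CH2–C4H(Et)–C3H(OTES)CH2CH2OTBDPS
Conditions: Zn dust, TMSCl/BrCH2CH2Br (cat.), LiCl, THF, 40 °C; then 12, Pd(PPh3)4 (5 mol %), THF, 50 °C
Reagents that add atoms: none
Why: Negishi coupling of the primary alkylzinc with the vinyl iodide proceeds with retention of alkene geometry, so C5 ends up cis to CH2O (Z). This is done before any peroxide exists, because Pd(0) would ionise an allylic peroxide.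

**Step 12**
Reactants: 13
Product: 14 C3 secondary alcohol (TES removed)
Conditions: PPTS, MeOH, 0 °C to rt
Reagents that add atoms: none
Why: A secondary TES ether is cleaved far faster than a primary TBS or TBDPS ether, so only C3–OH is freed.

**Step 13**
Reactants: 14
Product: 15 C3 mesylate (3R)
Conditions: MsCl, Et3N, CH2Cl2, 0 °C
Reagents that add atoms: MsCl, CS(=O)(=O)Cl
Why: This makes the leaving group for inversion at C3; the configuration is retained in this step.

**Step 14**
Reactants: 15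
Product: 16 (Z)-allylic alcohol (primary TBS removed)
Conditions: CSA (10 mol %), MeOH/CH2Cl2 1:1, 0 °C
Reagents that add atoms: none
Why: Acid-catalysed methanolysis removes the primary allylic TBS ether selectively and leaves TBDPS and the mesylate.

**Step 15**
Reactants: 16
Product: 17 epoxy alcohol (epoxide C(j) R, C6 S), C3 mesylate retained
Conditions: Ti(OiPr)4, D-(−)-diethyl tartrate, TBHP, 3 Å MS, CH2Cl2, −20 °C
Reagents that add atoms: tert-butyl hydroperoxide, CC(C)(C)OO
Why: In Sharpless asymmetric epoxidation the D-tartrate face plus the Z geometry fix the tertiary epoxide carbon as S, the precursor of C6 (R) after inversion.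

**Step 16**
Reactants: 17
Product: 18 hydroperoxy epoxy alcohol (C3 now S)
Conditions: 50 % aq. H2O2 (30 equiv), Cs2CO3, DMF/THF, 0 °C to rt
Reagents that add atoms: hydrogen peroxide, OO
Why: SN2 displacement of the secondary mesylate by HOO⁻ inverts C3 from R to S, giving the required 3S peroxide carbon.

**Step 17**
Reactants: 18
Product: 19 1,2-dioxane diol, (3S,4S,6R) ring, C6–CH(OH)CH2OH
Conditions: Ti(OiPr)4 (1.2 equiv), CH2Cl2, rt (if step 16 does not already cyclise)
Reagents that add atoms: none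
Why: Ti-chelated epoxy alcohol undergoes 6-exo-tet opening at the tertiary carbon by the hydroperoxide. Inversion converts the S epoxide carbon into R-configured C6, forming the only ring.

**Step 18**
Reactants: 19
Product: 20 (3S,4S,6R)-4,6-diethyl-3-[2-(TBDPS-oxy)ethyl]-1,2-dioxane-6-carbaldehyde
Conditions: NaIO4, THF/H2O 4:1, 0 °C to rt
Reagents that add atoms: none
Why: Malaprade cleavage of the vicinal diol gives a non-enolisable α-peroxy aldehyde; C6 is untouched.

**Step 19**
Reactants: 21 2-bromobutanal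
Product: 22 (1-formylpropylidene)triphenylphosphorane
Conditions: PPh3, CH2Cl2, rt; then aq. NaOH
Reagents that add atoms: triphenylphosphine, c1ccc(cc1)P(c1ccccc1)c1ccccc1
Why: Phosphonium salt formation followed by deprotonation gives the stabilised aldehyde ylide.

**Step 20**
Reactants: 20, 22
Product: 23 (2E)-2-ethyl-3-(dioxanyl)prop-2-enal
Conditions: toluene, 80 °C
Reagents that add atoms: none
Why: A stabilised ylide gives an E-enal with CHO trans to the bulky quaternary C6, which is the C(i)=C(j) geometry of the target.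

**Step 21**
Reactants: 23, 22
Product: 24 (2E,4E)-2,4-diethyl-5-(dioxanyl)penta-2,4-dienal
Conditions: toluene, 90 °C
Reagents that add atoms: none
Why: A second stabilised-ylide Wittig extends the chain and builds the C(h)=C(e) alkene to be reduced.

**Step 22**
Reactants: 24
Product: 25 (2R,4E)-2,4-diethyl-5-(dioxanyl)pent-4-enal
Conditions: ene-reductase (Old Yellow Enzyme family, flavin-dependent oxidoreductase), NADP⁺ (cat.), glucose/GDH, KPi pH 7, 15 % DMSO, 30 °C
Reagents that add atoms: none
Why: Hydride from reduced FMN adds to Cβ and a tyrosine protonates Cα, so the enzyme sets the α-stereocentre (R); the isolated γ,δ-alkene is not reduced.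

**Step 23**
Reactants: 26 1-bromopropane, 27 1-phenyl-1H-tetrazole-5-thiol
Product: 28 5-(propylthio)-1-phenyl-1H-tetrazole
Conditions: K2CO3, acetone, reflux
Reagents that add atoms: none
Why: S-alkylation (SN2) builds the sulfide.

**Step 24**
Reactants: 28
Product: 29 5-(propylsulfonyl)-1-phenyl-1H-tetrazole
Conditions: 30 % H2O2, (NH4)6Mo7O24 (cat.), EtOH, 0 °C to rt
Reagents that add atoms: hydrogen peroxide, OO
Why: Molybdate-catalysed oxidation of sulfide to sulfone; no stereocentre is involved.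

**Step 25**
Reactants: 25, 29
Product: 30 TBDPS ether of the target, with the (E)-alkene
Conditions: KHMDS, DME, −60 °C, then 25, warm to rt
Reagents that add atoms: none
Why: Julia–Kocienski olefination of the PT sulfone with an α-branched aldehyde gives the E-disubstituted alkene; the α-stereocentre is not touched.

**Step 26**
Reactants: 30
Product: 31 primary alcohol
Conditions: TBAF/AcOH (1:1), THF, rt
Reagents that add atoms: none
Why: Buffered fluoride removes TBDPS without base-induced Kornblum–DeLaMare cleavage of the peroxide.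

**Step 27**
Reactants: 31
Product: 32 Plakortide N
Conditions: TEMPO (20 mol %), PhI(OAc)2 (4 equiv), MeCN/H2O 1:1, rt
Reagents that add atoms: water, O
Why: TEMPO/BAIB oxidation goes through the aldehyde hydrate to the acid under mildly acidic conditions, which avoids retro-oxa-Michael loss of the β-peroxide.

---

**Compound list**

| No. | Name | SMILES | Role |
|---|---|---|---|
| 1 | ethyl 3-hydroxypropanoate | CCOC(=O)CCO | starting material |
| 2 | ethyl 3-(TBDPS-oxy)propanoate | CCOC(=O)CCO[Si](c1ccccc1)(c1ccccc1)C(C)(C)C | intermediate |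
| 3 | 3-(TBDPS-oxy)propanoic acid | OC(=O)CCO[Si](c1ccccc1)(c1ccccc1)C(C)(C)C | intermediate |
| 4 | ethyl 5-(TBDPS-oxy)-3-oxopentanoate | CCOC(=O)CC(=O)CCO[Si](c1ccccc1)(c1ccccc1)C(C)(C)C | intermediate |
| 5 | ethyl (3R)-3-hydroxy-5-(TBDPS-oxy)pentanoate | CCOC(=O)C[C@H](O)CCO[Si](c1ccccc1)(c1ccccc1)C(C)(C)C | intermediate |
| 6 | ethyl (2R,3R)-2-ethyl-3-hydroxy-5-(TBDPS-oxy)pentanoate | CCOC(=O)[C@H](CC)[C@H](O)CCO[Si](c1ccccc1)(c1ccccc1)C(C)(C)C | intermediate |
| 7 | (2R,3R)-2-ethyl-5-(TBDPS-oxy)-3-(TES-oxy)pentanoate, ethyl ester | CCOC(=O)[C@H](CC)[C@H](O[Si](CC)(CC)CC)CCO[Si](c1ccccc1)(c1ccccc1)C(C)(C)C | intermediate |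
| 8 | (2S,3R)-2-ethyl-5-(TBDPS-oxy)-3-(TES-oxy)pentan-1-ol | OC[C@H](CC)[C@H](O[Si](CC)(CC)CC)CCO[Si](c1ccccc1)(c1ccccc1)C(C)(C)C | intermediate |
| 9 | (2R,3R)-2-ethyl-1-iodo-5-(TBDPS-oxy)-3-(TES-oxy)pentane | IC[C@H](CC)[C@H](O[Si](CC)(CC)CC)CCO[Si](c1ccccc1)(c1ccccc1)C(C)(C)C | intermediate |
| 10 | pent-2-yn-1-ol | CCC#CCO | starting material |
| 11 | (2Z)-3-iodopent-2-en-1-ol | CC/C(I)=C/CO | intermediate |
| 12 | (Z)-3-iodopent-2-enyl TBS ether | CC/C(I)=C/CO[Si](C)(C)C(C)(C)C | intermediate |
| 13 | (Z)-allyl TBS ether, C3 (R)-OTES, C4 (S)-Et | CC/C(C[C@H](CC)[C@H](O[Si](CC)(CC)CC)CCO[Si](c1ccccc1)(c1ccccc1)C(C)(C)C)=C/CO[Si](C)(C)C(C)(C)C | intermediate |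
| 14 | as 13, C3–OH | CC/C(C[C@H](CC)[C@H](O)CCO[Si](c1ccccc1)(c1ccccc1)C(C)(C)C)=C/CO[Si](C)(C)C(C)(C)C | intermediate |
| 15 | as 13, C3–OMs | CC/C(C[C@H](CC)[C@H](OS(C)(=O)=O)CCO[Si](c1ccccc1)(c1ccccc1)C(C)(C)C)=C/CO[Si](C)(C)C(C)(C)C | intermediate |
| 16 | (Z)-allylic alcohol, C3–OMs | CC/C(C[C@H](CC)[C@H](OS(C)(=O)=O)CCO[Si](c1ccccc1)(c1ccccc1)C(C)(C)C)=C/CO | intermediate |
| 17 | epoxy alcohol (epoxide C(j) R, C6 S), C3–OMs | OC[C@H]1O[C@@]1(CC)C[C@H](CC)[C@H](OS(C)(=O)=O)CCO[Si](c2ccccc2)(c2ccccc2)C(C)(C)C | intermediate |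
| 18 | hydroperoxy epoxy alcohol (C3 S) | OC[C@H]1O[C@@]1(CC)C[C@H](CC)[C@@H](OO)CCO[Si](c2ccccc2)(c2ccccc2)C(C)(C)C | intermediate |
| 19 | (3S,4S,6R)-1,2-dioxane with C6–CH(OH)CH2OH | OC[C@@H](O)[C@@]1(CC)C[C@H](CC)[C@H](CCO[Si](c2ccccc2)(c2ccccc2)C(C)(C)C)OO1 | intermediate |
| 20 | (3S,4S,6R)-4,6-diethyl-3-[2-(TBDPS-oxy)ethyl]-1,2-dioxane-6-carbaldehyde | O=C[C@@]1(CC)C[C@H](CC)[C@H](CCO[Si](c2ccccc2)(c2ccccc2)C(C)(C)C)OO1 | intermediate |
| 21 | 2-bromobutanal | CCC(Br)C=O | starting material |
| 22 | (1-formylpropylidene)triphenylphosphorane | CCC(C=O)=P(c1ccccc1)(c1ccccc1)c1ccccc1 | intermediate |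
| 23 | (2E)-2-ethyl-3-(dioxanyl)prop-2-enal | O=C/C(CC)=C/[C@@]1(CC)C[C@H](CC)[C@H](CCO[Si](c2ccccc2)(c2ccccc2)C(C)(C)C)OO1 | intermediate |
| 24 | (2E,4E)-2,4-diethyl-5-(dioxanyl)penta-2,4-dienal | O=C/C(CC)=C/C(CC)=C/[C@@]1(CC)C[C@H](CC)[C@H](CCO[Si](c2ccccc2)(c2ccccc2)C(C)(C)C)OO1 | intermediate |
| 25 | (2R,4E)-2,4-diethyl-5-(dioxanyl)pent-4-enal | O=C[C@H](CC)C/C(=C/[C@@]1(CC)C[C@H](CC)[C@H](CCO[Si](c2ccccc2)(c2ccccc2)C(C)(C)C)OO1)CC | intermediate |
| 26 | 1-bromopropane | CCCBr | starting material |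
| 27 | 1-phenyl-1H-tetrazole-5-thiol | Sc1nnnn1-c1ccccc1 | starting material |
| 28 | 1-phenyl-5-(propylthio)-1H-tetrazole | CCCSc1nnnn1-c1ccccc1 | intermediate |
| 29 | 1-phenyl-5-(propylsulfonyl)-1H-tetrazole | CCCS(=O)(=O)c1nnnn1-c1ccccc1 | intermediate |
| 30 | TBDPS ether of target | CC/C=C/[C@H](CC)C/C(=C/[C@@]1(CC)C[C@H](CC)[C@H](CCO[Si](c2ccccc2)(c2ccccc2)C(C)(C)C)OO1)CC | intermediate |
| 31 | primary alcohol analogue | CC/C=C/[C@H](CC)C/C(=C/[C@@]1(CC)C[C@H](CC)[C@H](CCO)OO1)CC | intermediate |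
| 32 | Plakortide N, 2-{(3S,4S,6R)-6-[(1E,4R,5E)-2,4-diethylocta-1,5-dien-1-yl]-4,6-diethyl-1,2-dioxan-3-yl}acetic acid | CC/C=C/[C@H](CC)C/C(=C/[C@@]1(CC)C[C@H](CC)[C@H](CC(=O)O)OO1)CC | target |

---

**Total steps:** 27. **Longest linear sequence:** 22 (steps 1–8, 11–18, 20–22, 25–27).

**Three steps most likely to fail**
1. **Step 16** (H2O2 displacement of the hindered secondary mesylate; elimination competes). Fallback: skip the sulfonate and invert C3 by Mitsunobu reaction of the free C3 alcohol with triethylsilyl hydroperoxide, then remove the silyl group, using epoxy alcohol 17 with its primary OH silylated.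
2. **Step 17** (opening of the tertiary epoxide by the hydroperoxide). Fallback: reverse the roles of the two partners. Open the epoxide of 17 intermolecularly with H2O2 under Ti(OiPr)4 to give the tertiary hydroperoxide, then close the ring by intramolecular SN2 at the retained C3 mesylate (Cs2CO3).
3. **Step 22** (ene-reductase acceptance and ee on the large, peroxide-containing dienal). Fallback: make the (R)-C(e) unit earlier by Cu/Josiphos asymmetric conjugate addition of EtMgBr to ethyl (2E,4E)-hepta-2,4-dienoate. Convert that ester to a PT sulfone and join it to aldehyde 20 by Julia–Kocienski olefination, separating the E/Z trisubstituted alkenes on AgNO3–silica.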